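The numbers in the tables were computed for an exercise.

Early in the green run I read 2% product at 5.00 h, and none of the solid reagent starts in solution, so I expected a start-up lag.

| setting | green | teal | flask |
|---|---|---|---|
| starting material | 0.010 M | 0.015 M | 0.010 M |
| solid reagent | 1 equiv | 1 equiv | 1.00 equiv |
| free catalyst | 0.98 mol% | 0.98 mol% | 0.98 mol% |
| remark | the very flask that is asked about, followed so far | run made earlier |  |
| time |  |  | 4.0 d |

green run (percent of the starting material charged)

| time / h | product / % | starting material / % |
|---|---|---|
| 1.50 | 1 | 98 |
| 3.00 | 2 | 99 |
| 5.00 | 2 | 94 |
| 10.0 | 10 | 92 |
| 20.0 | 21 | 75 |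

teal run (percent of the starting material charged)

| time / d | product / % | starting material / % |
|---|---|---|
| 0.625 | 13 | 86 |
| 1.04 | 26 | 76 |
| 1.67 | 38 | 63 |
| 2.50 | 51 | 48 |
| 3.00 | 60 | 37 |

(scatter of a reading: 1.5 percentage points)

- product present at 4.0 d, in percent of the starting material charged
- starting material present at 4.0 d, in percent of the starting material charged

- what is said of product includes idle complex
- solid reagent is a solid; its amount is given per volume of the solution
- the earlier runs were read with a standard deviation of 1.5 percentage points
- what may be going on: solid reagent <-> coupling partner; free catalyst + product <-> idle complex; starting material + free catalyst -> catalyst intermediate A; coupling partner + catalyst intermediate A -> catalyst intermediate B; catalyst intermediate A -> spent catalyst; catalyst intermediate B -> free catalyst + product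
- at the start none of the solid reagent is in solution

1. I followed one molecule of starting material and asked for its chance per day of being taken up, its hazard (an apparent pseudo-first-order constant). While the hazard stays constant, the fraction of the charge left falls as the exponential of minus hazard times time.
2. Green held 92% at 10.0 h and 75% at 20.0 h. Teal, at 15 h, held 86%, between those fractions, although it started at 0.015 M against 0.010 M. So I used teal's hazard for the green flask.
3. Teal's last reading, counted from the start, gave 0.331 d⁻¹, which leaves 26.6% at 4.0 d.
4. The weak link was the lag inside that number: teal's first reading gave 0.241 d⁻¹, lower. So I reforged it from teal's first and last readings, which gave 0.355 d⁻¹, the running hazard.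
5. Running that from green's last reading left 24.4% starting material. The remainder, 75.6%, I committed to as product, within the loading of 0.98 mol%.

The forecast, which differed from my reckoning, took “dissolution of the solid, proportional to the solid remaining, as the rate limit” and gave 68% (57% to 76%) product and 30% (22% to 41%) starting material.

The green flask gave 75.8% product and 23.9% starting material.

    solid reagent ⇌ coupling partner, rate k1*(cs1 - [coupling partner]) while solid is left; crystals form when [coupling partner] > cs1 (solubility = 3.80 mM, k = 0.0440 h⁻¹)
    free catalyst + product ⇌ idle complex (K = 140 M⁻¹, k = 5.80 M⁻¹ h⁻¹)
    starting material + free catalyst → catalyst intermediate A (k = 490 M⁻¹ h⁻¹)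
    coupling partner + catalyst intermediate A → catalyst intermediate B (k = 40000 M⁻¹ h⁻¹)
    catalyst intermediate A → spent catalyst (k = 0.0510 h⁻¹)
    catalyst intermediate B → free catalyst + product (k = 2.00 h⁻¹)

Reckoned from its last reading, with that reading's scatter, to that result, the running hazard of the green flask came to 0.361 d⁻¹, beside the 0.355 d⁻¹ I had carried. For the neighbouring flask with 0.24 mol% of free catalyst, I scaled the running hazard with the loading, which gave 0.0870 d⁻¹. Counted from the charge, that leaves 70.6% starting material at 4.0 d. That neighbouring flask held 72.8% starting material and 27.0% product.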